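**Retrosynthetic overview**

1. Target 22 ⇐ ketone 20: the C1 carbonyl becomes the exocyclic methylene (Peterson olefination) and the silyl ether is removed.
2. 20 ⇐ oxygen-bridged enol ether 19 by HCl: C9–O is exchanged for C9–Cl with retention through the C10 bromonium ion. This gives the trans-diequatorial Br/Cl pair; direct BrCl addition to the ring B alkene would add trans-diaxially with bromine anti to C5 and give the wrong diastereomer.
3. 19 ⇐ 13: C4–Br by reagent-controlled enolate hydroxylation and SN2 inversion, C3–OH by cis-selective hydride reduction.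
4. 13 ⇐ spiro vinylogous ester 11 by the proposed transannular carbonyl-oxygen bromocyclisation, which sets C9 and C10 and transposes the ring A carbonyl.
5. 11 ⇐ dimedone: ring A is bought, C6 is set by Pd-catalysed decarboxylative asymmetric allylation, ring B is closed second by metathesis; the oxygen bridge is temporary.

Assumption: the target locants (C1 methylidene carbon, C3 carbinol, C4 CHBr, C5 CMe2, C6 spiro, C9 CCl, C10 CHBr) are kept for all spiro compounds, and the facial sense of the two reagent-controlled steps (4 and 7) is taken from the standard models for simpler substrates.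

**Route**

Step 1
Reactants: 1 dimedone (5,5-dimethylcyclohexane-1,3-dione); 2 2-methylpropan-1-ol
Product: 3 5,5-dimethyl-3-(2-methylpropoxy)cyclohex-2-en-1-one
Conditions: TsOH·H2O (2 mol %), toluene, reflux, Dean–Stark trap
Reagents that add atoms: none
Why: Acid-catalysed enol etherification of a cyclic 1,3-dione with azeotropic removal of water gives the vinylogous ester; no stereocentre is formed.

Step 2
Reactants: 3 5,5-dimethyl-3-(2-methylpropoxy)cyclohex-2-en-1-one; 4 4-iodo-2-methylbut-1-ene
Product: 6 5,5-dimethyl-6-(3-methylbut-3-en-1-yl)-3-(2-methylpropoxy)cyclohex-2-en-1-one (racemic), via lithium enolate 5 (not isolated)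
Conditions: LiN(iPr)2, THF, −78 °C; then 4, DMPU, −78 → 0 °C
Reagents that add atoms: none
Why: Kinetic deprotonation of the vinylogous ester takes place at the alpha-prime carbon C6 and the lithium enolate is alkylated by the primary iodide (Stork–Danheiser-type enolate alkylation); the new centre is racemic and is erased in step 3.

Step 3
Reactants: 6 5,5-dimethyl-6-(3-methylbut-3-en-1-yl)-3-(2-methylpropoxy)cyclohex-2-en-1-one; 7 allyl chloroformate (prop-2-en-1-yl carbonochloridate)
Product: 9 3,3-dimethyl-2-(3-methylbut-3-en-1-yl)-5-(2-methylpropoxy)cyclohexa-1,5-dien-1-yl prop-2-en-1-yl carbonate, via lithium enolate 8 (not isolated)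
Conditions: LiN(iPr)2, TMEDA, THF, −78 °C; then 7, −78 °C
Reagents that add atoms: none
Why: The fully substituted alpha-prime enolate is acylated on oxygen by the chloroformate (enol carbonate formation), which stores the C6 enolate in latent form for step 4; no stereocentre remains.

Step 4
Reactants: 9 3,3-dimethyl-2-(3-methylbut-3-en-1-yl)-5-(2-methylpropoxy)cyclohexa-1,5-dien-1-yl prop-2-en-1-yl carbonate
Product: 10 (6S)-5,5-dimethyl-6-(3-methylbut-3-en-1-yl)-3-(2-methylpropoxy)-6-(prop-2-en-1-yl)cyclohex-2-en-1-one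
Conditions: Pd2(dba)3 (2.5 mol %, zerovalent palladium source), (R)-4-tert-butyl-2-{2-[bis(4-trifluoromethylphenyl)phosphanyl]-5-(trifluoromethyl)phenyl}-4,5-dihydro-1,3-oxazole (6 mol %), toluene, 25 → 40 °C
Reagents that add atoms: none
Why: Decarboxylative asymmetric allylic alkylation (enantioselective Tsuji allylation): zerovalent palladium ionises the allyl carbonate, CO2 is lost, and the allyl group is delivered within the chiral Pd–PHOX enolate complex to one face of C6, which sets the quaternary stereocentre (S here, R in the target after the priority change); the electron-poor ligand is chosen for this hindered, neopentyl-type enolate.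

Step 5
Reactants: 10 (6S)-5,5-dimethyl-6-(3-methylbut-3-en-1-yl)-3-(2-methylpropoxy)-6-(prop-2-en-1-yl)cyclohex-2-en-1-one
Product: 11 (6S)-5,5,9-trimethyl-3-(2-methylpropoxy)spiro[5.5]undeca-2,9-dien-1-one
Conditions: second-generation Grubbs catalyst RuCl2(=CHPh)(PCy3)(H2IMes) (5 mol %), CH2Cl2, 40 °C
Reagents that add atoms: none
Why: Ring-closing olefin metathesis between the monosubstituted and the 1,1-disubstituted alkene closes ring B as the trisubstituted cyclohexene and releases ethene; C6 is untouched.

Step 6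
Reactants: 11 (6S)-5,5,9-trimethyl-3-(2-methylpropoxy)spiro[5.5]undeca-2,9-dien-1-one
Product: 13 (6S,9R,10R)-10-bromo-1,9-epoxy-5,5,9-trimethylspiro[5.5]undec-1-en-3-one, via bridged dialkoxyallyl cation saccharinate 12 (not isolated)
Conditions: N-bromosaccharin (1.05 equiv), CH2Cl2, −60 → −30 °C, dark; then aqueous NaH2PO4/Na2HPO4 (pH 7), 0 °C
Reagents that add atoms: N-bromosaccharin O=C1N(Br)S(=O)(=O)c2ccccc12; water O
Why: Proposed new method: a transannular, dealkylative bromo-oxycyclisation in which the Lewis-basic carbonyl oxygen on C1 of the vinylogous ester captures the bromonium ion of the ring B alkene at the tertiary carbon C9 through a boat (cineole-type) transition state, so that oxygen must enter on the ring face that carries C1 and bromine on the opposite face (anti addition, C9 R and C10 R, bromine cis to C5); the resulting 1,3-dialkoxyallyl cation 12 is persistent, the weakly basic saccharinate counter-ion and the low temperature are chosen to disfavour irreversible bromination at C2, and buffered water then adds at the unhindered C3 and expels isobutanol, which leaves the carbonyl at C3 and the enol ether at C1; the closest known reactions are the bromoetherification of 4-(hydroxyalkyl)cyclohexenes to 2-oxabicyclo[2.2.2]octanes, the halo-enoletherification of 1,3-dicarbonyl enols and the halolactonisation of esters with loss of the O-alkyl group.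

Step 7
Reactants: 13 (6S,9R,10R)-10-bromo-1,9-epoxy-5,5,9-trimethylspiro[5.5]undec-1-en-3-one
Product: 15 (4S,6S,9R,10R)-10-bromo-1,9-epoxy-4-hydroxy-5,5,9-trimethylspiro[5.5]undec-1-en-3-one, via sodium dienolate 14 (not isolated)
Conditions: NaN(SiMe3)2, THF, −78 °C; then (+)-(camphorylsulfonyl)oxaziridine, −78 → −40 °C
Reagents that add atoms: (+)-(camphorylsulfonyl)oxaziridine CC1(C)C2CCC13CS(=O)(=O)N4OC34C2
Why: Davis oxidation of an enolate: C4 is the only enolisable position of 13, and because ring A of 13 is flat with the two carbon bridges of the cage placed symmetrically on its two faces the substrate has no bias, so the C4 configuration (S, hydroxyl anti to C11) is fixed by the chiral N-sulfonyloxaziridine (reagent control), the minor epimer being removed by crystallisation at 18.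

Step 8
Reactants: 15 (4S,6S,9R,10R)-10-bromo-1,9-epoxy-4-hydroxy-5,5,9-trimethylspiro[5.5]undec-1-en-3-one
Product: 17 (4R,6S,9R,10R)-4,10-dibromo-1,9-epoxy-5,5,9-trimethylspiro[5.5]undec-1-en-3-one, via triflate 16 (not isolated)
Conditions: Tf2O, 2,6-lutidine, CH2Cl2, −78 °C; then LiBr, THF, −40 → 0 °C
Reagents that add atoms: lithium bromide [Li+].[Br-]
Why: O-Triflation followed by SN2 displacement with bromide inverts C4 (S to R, bromine now syn to C11); substitution at a carbon that is alpha to a carbonyl group and next to a quaternary carbon is modelled by the clean inversions of pantolactone triflate, and no beta-hydrogen is available for elimination.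

Step 9
Reactants: 17 (4R,6S,9R,10R)-4,10-dibromo-1,9-epoxy-5,5,9-trimethylspiro[5.5]undec-1-en-3-one
Product: 18 (3S,4R,6S,9R,10R)-4,10-dibromo-1,9-epoxy-5,5,9-trimethylspiro[5.5]undec-1-en-3-ol
Conditions: iBu2AlH, toluene/CH2Cl2, −78 °C; then aqueous KNaC4H4O6 (potassium sodium tartrate)
Reagents that add atoms: none
Why: 1,2-Reduction of the enone-type carbonyl with a bulky aluminium hydride, in which hydride adds anti to the pseudoaxial C4–Br bond (polar Felkin–Anh control in an alpha-bromo ketone) and so sets C3 (S) with the hydroxyl cis to bromine.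

Step 10
Reactants: 18 (3S,4R,6S,9R,10R)-4,10-dibromo-1,9-epoxy-5,5,9-trimethylspiro[5.5]undec-1-en-3-ol
Product: 19 tert-butyl{[(3S,4R,6S,9R,10R)-4,10-dibromo-1,9-epoxy-5,5,9-trimethylspiro[5.5]undec-1-en-3-yl]oxy}dimethylsilane
Conditions: TBSOTf, 2,6-lutidine, CH2Cl2, −78 °C
Reagents that add atoms: tert-butyldimethylsilyl trifluoromethanesulfonate CC(C)(C)[Si](C)(C)OS(=O)(=O)C(F)(F)F
Why: Silylation of the secondary alcohol under buffered conditions gives an ether that suppresses ionisation at C3 in step 11 and elimination or retro-aldol chemistry in step 12; no stereocentre is touched.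

Step 11
Reactants: 19 tert-butyl{[(3S,4R,6S,9R,10R)-4,10-dibromo-1,9-epoxy-5,5,9-trimethylspiro[5.5]undec-1-en-3-yl]oxy}dimethylsilane
Product: 20 (3S,4R,6S,9R,10R)-4,10-dibromo-3-{[tert-butyl(dimethyl)silyl]oxy}-9-chloro-5,5,9-trimethylspiro[5.5]undecan-1-one
Conditions: HCl (2 M in Et2O, 1.2 equiv), CH2Cl2, −78 → −30 °C
Reagents that add atoms: hydrogen chloride Cl
Why: Acidolysis of a tertiary-alkyl enol ether (the reactivity of tert-butyl ether or ester cleavage by HCl): protonation at C2 gives the C1 oxocarbenium ion, the C9–O bond ionises with anchimeric assistance by the antiperiplanar bromine on C10, and chloride returns to the tertiary carbon C9 on the face that oxygen has just left (double inversion, net retention), so C9 (R) and C10 (R) are kept and the trans-diequatorial bromochloride is formed together with the C1 ketone.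

Step 12
Reactants: 20 (3S,4R,6S,9R,10R)-4,10-dibromo-3-{[tert-butyl(dimethyl)silyl]oxy}-9-chloro-5,5,9-trimethylspiro[5.5]undecan-1-one
Product: 22 (3S,4R,6R,9R,10R)-4,10-dibromo-9-chloro-5,5,9-trimethyl-1-methylidenespiro[5.5]undecan-3-ol (target), via beta-hydroxysilane 21 (not isolated)
Conditions: Me3SiCH2Li, CeCl3, THF, −78 °C; then 48% aqueous HF, MeCN, 0 → 23 °C
Reagents that add atoms: (trimethylsilyl)methyllithium [Li]C[Si](C)(C)C
Why: Peterson olefination: the organocerium reagent adds to the hindered, enolisable C1 ketone without deprotonation, HF then causes anti elimination of the beta-hydroxysilane to the exocyclic methylene group and cleaves the silyl ether in the same flask; the transient C1 carbinol centre is lost again and all five stereocentres stay as set.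

**Compound list**

1 | dimedone (5,5-dimethylcyclohexane-1,3-dione) | CC1(C)CC(=O)CC(=O)C1 | starting material
2 | 2-methylpropan-1-ol | CC(C)CO | starting material
3 | 5,5-dimethyl-3-(2-methylpropoxy)cyclohex-2-en-1-one | CC(C)COC1=CC(=O)CC(C)(C)C1 | intermediate
4 | 4-iodo-2-methylbut-1-ene | C=C(C)CCI | starting material
5 | lithium 3,3-dimethyl-5-(2-methylpropoxy)cyclohexa-1,5-dien-1-olate (formed in the flask) | [Li+].[O-]C1=CC(C)(C)CC(OCC(C)C)=C1 | intermediate
6 | 5,5-dimethyl-6-(3-methylbut-3-en-1-yl)-3-(2-methylpropoxy)cyclohex-2-en-1-one (racemic) | CC(C)COC1=CC(=O)C(CCC(C)=C)C(C)(C)C1 | intermediate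
7 | allyl chloroformate | C=CCOC(Cl)=O | starting material
8 | lithium 3,3-dimethyl-2-(3-methylbut-3-en-1-yl)-5-(2-methylpropoxy)cyclohexa-1,5-dien-1-olate (formed in the flask) | [Li+].[O-]C1=C(CCC(C)=C)C(C)(C)CC(OCC(C)C)=C1 | intermediate
9 | 3,3-dimethyl-2-(3-methylbut-3-en-1-yl)-5-(2-methylpropoxy)cyclohexa-1,5-dien-1-yl prop-2-en-1-yl carbonate | C=CCOC(=O)OC1=C(CCC(C)=C)C(C)(C)CC(OCC(C)C)=C1 | intermediate
10 | (6S)-5,5-dimethyl-6-(3-methylbut-3-en-1-yl)-3-(2-methylpropoxy)-6-(prop-2-en-1-yl)cyclohex-2-en-1-one | O=C1C=C(OCC(C)C)CC(C)(C)[C@@]1(CC=C)CCC(C)=C | intermediate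
11 | (6S)-5,5,9-trimethyl-3-(2-methylpropoxy)spiro[5.5]undeca-2,9-dien-1-one | O=C1C=C(OCC(C)C)CC(C)(C)[C@@]12CCC(C)=CC2 | intermediate
12 | (6S,9R,10R)-10-bromo-1,9-epoxy-5,5,9-trimethyl-3-(2-methylpropoxy)spiro[5.5]undec-1-en-3-ylium saccharinate (1,3-dialkoxyallyl cation, formed in the flask) | CC(C)C[O+]=C1CC(C)(C)[C@@]23CC[C@@](C)(OC2=C1)[C@H](Br)C3.O=C1[N-]S(=O)(=O)c2ccccc12 | intermediate
13 | (6S,9R,10R)-10-bromo-1,9-epoxy-5,5,9-trimethylspiro[5.5]undec-1-en-3-one | O=C1CC(C)(C)[C@@]23CC[C@@](C)(OC2=C1)[C@H](Br)C3 | intermediate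
14 | sodium (6S,9R,10R)-10-bromo-1,9-epoxy-5,5,9-trimethylspiro[5.5]undeca-1,3-dien-3-olate (formed in the flask) | [Na+].[O-]C1=CC(C)(C)[C@@]23CC[C@@](C)(OC2=C1)[C@H](Br)C3 | intermediate
15 | (4S,6S,9R,10R)-10-bromo-1,9-epoxy-4-hydroxy-5,5,9-trimethylspiro[5.5]undec-1-en-3-one | O=C1[C@@H](O)C(C)(C)[C@@]23CC[C@@](C)(OC2=C1)[C@H](Br)C3 | intermediate
16 | (4S,6S,9R,10R)-10-bromo-1,9-epoxy-5,5,9-trimethyl-3-oxospiro[5.5]undec-1-en-4-yl trifluoromethanesulfonate (formed in the flask) | O=C1[C@@H](OS(=O)(=O)C(F)(F)F)C(C)(C)[C@@]23CC[C@@](C)(OC2=C1)[C@H](Br)C3 | intermediate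
17 | (4R,6S,9R,10R)-4,10-dibromo-1,9-epoxy-5,5,9-trimethylspiro[5.5]undec-1-en-3-one | O=C1[C@H](Br)C(C)(C)[C@@]23CC[C@@](C)(OC2=C1)[C@H](Br)C3 | intermediate
18 | (3S,4R,6S,9R,10R)-4,10-dibromo-1,9-epoxy-5,5,9-trimethylspiro[5.5]undec-1-en-3-ol | O[C@@H]1[C@H](Br)C(C)(C)[C@@]23CC[C@@](C)(OC2=C1)[C@H](Br)C3 | intermediate
19 | tert-butyl{[(3S,4R,6S,9R,10R)-4,10-dibromo-1,9-epoxy-5,5,9-trimethylspiro[5.5]undec-1-en-3-yl]oxy}dimethylsilane | CC(C)(C)[Si](C)(C)O[C@@H]1[C@H](Br)C(C)(C)[C@@]23CC[C@@](C)(OC2=C1)[C@H](Br)C3 | intermediate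
20 | (3S,4R,6S,9R,10R)-4,10-dibromo-3-{[tert-butyl(dimethyl)silyl]oxy}-9-chloro-5,5,9-trimethylspiro[5.5]undecan-1-one | O=C1C[C@H](O[Si](C)(C)C(C)(C)C)[C@H](Br)C(C)(C)[C@@]12CC[C@@](C)(Cl)[C@H](Br)C2 | intermediate
21 | (3S,4R,6S,9R,10R)-4,10-dibromo-3-{[tert-butyl(dimethyl)silyl]oxy}-9-chloro-5,5,9-trimethyl-1-[(trimethylsilyl)methyl]spiro[5.5]undecan-1-ol (either C1 epimer, formed in the flask) | C[Si](C)(C)CC1(O)C[C@H](O[Si](C)(C)C(C)(C)C)[C@H](Br)C(C)(C)[C@@]12CC[C@@](C)(Cl)[C@H](Br)C2 | intermediate
22 | (3S,4R,6R,9R,10R)-4,10-dibromo-9-chloro-5,5,9-trimethyl-1-methylidenespiro[5.5]undecan-3-ol | C=C1C[C@H](O)[C@H](Br)C(C)(C)[C@@]12CC[C@@](C)(Cl)[C@H](Br)C2 | target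

**Summary**

Total step count: 12. Longest linear sequence: 12 steps from dimedone.

Steps most likely to fail:

Step 6 (the proposed new step). The risks are irreversible bromination at C2 of the vinylogous ester and intermolecular capture of the bromonium ion. The fallback uses known chemistry, sets out from 11 and comes back at 13. Compound 11 is hydrolysed with 1 M aqueous HCl in THF at 23 °C to the enolised (6S)-5,5,9-trimethylspiro[5.5]undec-9-ene-1,3-dione F1. The free enol is then cyclised with NBS in CH2Cl2 at −78 → −30 °C, an established bromo-enoletherification of a 1,3-dicarbonyl enol. Only the oxygen on C1 can reach C9, so the same bridged enol ether 13 with the same C9 and C10 configuration results.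

Step 8. The risks are slow SN2 substitution at the neopentyl-type C4 and bromide-induced epimerisation of the product. The fallback gives up reagent control at C4, sets out from 13 and comes back at 17, so steps 7 and 8 are both bypassed. Compound 13 is converted with LiN(SiMe3)2 and Me3SiCl in THF at −78 °C into the trimethylsilyl dienol ether F2. NBS in THF at −78 °C brominates it at C4 and gives 17 together with its C4 epimer, the (4S)-dibromide F3, in a ratio near 1:1. Compound 17 is separated by HPLC, and F3 is re-equilibrated with DBU and recycled.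

Step 11. The risks are ionisation at C3, loss of the silyl ether, chloride attack at C10 in place of C9, and loss of bromonium from the intermediate ion with re-addition to the wrong face. The fallback separates ring opening from chlorination, sets out from 19 and comes back at 20. Oxalic acid in wet THF at 0 °C hydrolyses the enol ether without breaking the C9–O bond and gives the 9-hydroxy ketone F4. SOCl2 with catalytic TiCl4 in CH2Cl2 at −20 °C then converts it by way of the chlorosulfite F5 into 20 with retention, through collapse of the chlorosulfite assisted by the neighbouring bromine.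

**Further compounds**

F1 | step 6 | (6S)-5,5,9-trimethylspiro[5.5]undec-9-ene-1,3-dione | O=C1CC(=O)CC(C)(C)[C@@]12CCC(C)=CC2
F2 | step 8 | (6S,9R,10R)-10-bromo-1,9-epoxy-5,5,9-trimethyl-3-(trimethylsilyloxy)spiro[5.5]undeca-1,3-diene | C[Si](C)(C)OC1=CC(C)(C)[C@@]23CC[C@@](C)(OC2=C1)[C@H](Br)C3
F3 | step 8 | (4S,6S,9R,10R)-4,10-dibromo-1,9-epoxy-5,5,9-trimethylspiro[5.5]undec-1-en-3-one | O=C1[C@@H](Br)C(C)(C)[C@@]23CC[C@@](C)(OC2=C1)[C@H](Br)C3
F4 | step 11 | (3S,4R,6S,9R,10R)-4,10-dibromo-3-{[tert-butyl(dimethyl)silyl]oxy}-9-hydroxy-5,5,9-trimethylspiro[5.5]undecan-1-one | O=C1C[C@H](O[Si](C)(C)C(C)(C)C)[C@H](Br)C(C)(C)[C@@]12CC[C@@](C)(O)[C@H](Br)C2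
F5 | step 11 | (3S,4R,6S,9R,10R)-4,10-dibromo-3-{[tert-butyl(dimethyl)silyl]oxy}-5,5,9-trimethyl-1-oxospiro[5.5]undecan-9-yl chlorosulfite | O=C1C[C@H](O[Si](C)(C)C(C)(C)C)[C@H](Br)C(C)(C)[C@@]12CC[C@@](C)(OS(Cl)=O)[C@H](Br)C2
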